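**The task.** Answer 3 questions on the flask below, from the single earlier run.

| flask | solid substrate | partner | protic impurity | remark | time |
|---|---|---|---|---|---|
| epsilon | 1.1 M | 0.95 equiv | 1.1 M | run made earlier |  |
| flask | 1.1 M | 0.950 equiv | 0.550 M |  | 40 h |

- epsilon (time / h: product / %): 0.667: 0.3; 2.00: 3.0; 4.00: 7.9; 6.00: 12.4; 8.00: 15.2

(each reading ± 0.5 percentage points)

1. the product standing at 40 h, as a percentage of the solid substrate charged
2. the change that raises the amount of product at 40 h, in percent of the solid substrate charged most ("none" if none brings more than 2 percentage points) (Monday's / Sunday's / Saturday's / none)
3. amount of product at 40 h, in percent of the solid substrate charged, after Monday's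

- Monday's: doubling the amount of partner, all else as stated
- Sunday's: doubling the dissolution coefficient of the solid substrate, all else as stated
- Saturday's: doubling the solubility of the solid substrate, all else as stated

- solid, in amounts per volume of the solution: solid substrate
- reactions considered so far: solid substrate <-> dissolved substrate; dissolved substrate + partner <-> product; partner + protic impurity -> quenched reagent
- at the start none of the solid substrate is in solution
- no earlier run changes the charge of protic impurity; that part of a forecast is a guess

**Impurity load.** Take the partner charge, 1.04 M. This flask has L = −0.279, where the impurity load L is the common logarithm of protic impurity charge over partner charge. Below zero, impurity is the limiting reagent of the quench; above zero, partner is. The epsilon run stands at 0.0223. Monday's moves the flask to −0.580, while Sunday's and Saturday's leave L unchanged.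

**Upper bound.** Product starts under the partner charge, 95.0% of the solid substrate. Tighten this with the readings: the last increment, 2.8 percentage points, is smaller than the one before, 4.5 points. Holding it to 40 h gives 60.0%.

**Lower bound.** Take the epsilon run's 15.2% at 8.00 h, reached with twice this flask's impurity. The bracket spans 0.596 decades, and its logarithmic midpoint, my own figure, is 30.2%.

**The forecast.** It gives 40%, inside the bracket but above my midpoint, and 70% after Monday's, holding: “Partner is then nearly spent, so partner supply is limiting.”

    solid substrate ⇌ dissolved substrate, rate k1*(cs1 - [dissolved substrate]) while solid is left; crystals form when [dissolved substrate] > cs1 (solubility = 0.620 M, k = 0.156 h⁻¹)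
    dissolved substrate + partner ⇌ product (K = 1.50 L mol⁻¹, k = 0.191 L mol⁻¹ h⁻¹)
    partner + protic impurity → quenched reagent (k = 0.0356 L mol⁻¹ h⁻¹)

**The flask.** It gives 32.7%, inside the bracket. Monday's adds 27 points, reaching 59.6%, more than Saturday's 3.5 points or Sunday's 1.1 points. Partner stands at 36% of its charge at 40.0 h. With L at −0.279, this flask at 400 h holds 1.15% of its impurity and 24.8% of its partner. The neighbour with 2.2 M of impurity has L = 0.325, and at 40.0 h it holds 63.7% of its impurity, 10.9% of its partner and product at 12.0%.

(Readings and results are calculated with constants of no real substance, and the scatter is random.)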